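**Retrosynthetic overview** (drimane numbering for the decalin: ring A = C1–C5 and C10, ring B = C5–C10, side chain on C9)

1. The last bond made is the sp3–sp2 bond between the two-carbon arm on C9 and the (E)-trisubstituted olefin: Negishi coupling of a decalin alkylzinc with a ring C (E)-alkenyl iodide.
2. The route rests on the tetrasubstituted C8=C9 olefin of ring B. It lies where a C7=C8–C9=C10 diene leaves its new double bond after adding a C5=C6 dienophile tethered through C1–C4. Rings A and B are therefore closed together by one type-1 intramolecular Diels–Alder reaction of a trienal iminium ion (bonds C5–C10 and C6–C7), and the activating formyl group on C6 is then removed by decarbonylation.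
3. The trienal is built from but-3-yn-1-ol, 1-bromo-3-chloropropane and isobutyronitrile. Its (8E) tetrasubstituted olefin is set by alkoxide-directed syn-carbomagnesiation of a homopropargylic alcohol, iodination and Suzuki–Miyaura coupling.
4. Ring C is not formed in the route: it is the ring of 3-methylcyclohex-2-enone, and its one stereocentre is set by decarboxylative asymmetric allylation. Ring order: ring C (bought), then rings A and B together in step 9.

Key step: step 9

Assumption: the ligand antipode in step 14 (and the lipase preference in its fallback) is assigned by analogy with related substrates; if the first run shows the opposite sense, the other antipode (or the other resolved fraction) is used.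

**Step 1**
Reactants: 1 but-3-yn-1-ol; 2 1-bromo-3-chloropropane
Product: 4 7-chlorohept-3-yn-1-ol, via dilithio but-3-yn-1-ol 3 (not isolated)
Conditions: n-BuLi (2.1 equiv), THF/DMPU, −78 → 0 °C; then 2, −40 °C → rt; aq. work-up
Reagents that add atoms: none
Why: Acetylide alkylation (SN2), in which the carbon end of the O,C-dianion is the stronger nucleophile and bromide leaves much faster than chloride, so the chloride is kept for step 2.

**Step 2**
Reactants: 4 7-chlorohept-3-yn-1-ol; 5 2-methylpropanenitrile (isobutyronitrile)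
Product: 8 9-hydroxy-2,2-dimethylnon-6-ynenitrile, via lithiated nitrile 6 (not isolated), via lithium alkoxide 7 (not isolated)
Conditions: 5, LiN(i-Pr)2 (commercial solution), THF, −78 °C; 4 + n-BuLi (1.0 equiv), THF, −78 °C; combine, DMPU, NaI (10 mol%), → 45 °C
Reagents that add atoms: none
Why: SN2 alkylation of a tertiary α-cyano carbanion, a small and strong nucleophile that displaces primary chlorides, builds the quaternary C4 while the alcohol is masked as its lithium alkoxide.

**Step 3**
Reactants: 8 9-hydroxy-2,2-dimethylnon-6-ynenitrile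
Product: 10 (6E)-9-hydroxy-7-iodo-2,2,6-trimethylnon-6-enenitrile, via alkenylmagnesium bromide 9 (not isolated)
Conditions: MeMgBr (5 equiv), Fe(acac)3 (15 mol%), THF, −78 → 0 °C; then I2, THF, −78 °C → rt
Reagents that add atoms: methylmagnesium bromide C[Mg]Br; iodine II
Why: Iron-catalysed, alkoxide-directed syn-carbomagnesiation of a homopropargylic alcohol should deliver methyl to the distal alkyne carbon and magnesium to the proximal one (five-membered chelate), and iodinolysis with retention then fixes the (E) tetrasubstituted olefin, the hindered tertiary nitrile being inert to MeMgBr at or below 0 °C.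

**Step 4**
Reactants: 10 (6E)-9-hydroxy-7-iodo-2,2,6-trimethylnon-6-enenitrile
Product: 11 (6E)-9-[(tert-butyldimethylsilyl)oxy]-7-iodo-2,2,6-trimethylnon-6-enenitrile
Conditions: TBSCl, imidazole, DMF, rt
Reagents that add atoms: tert-butyldimethylsilyl chloride CC(C)(C)[Si](C)(C)Cl
Why: Standard silylation of an unhindered primary alcohol.

**Step 5**
Reactants: 11 (6E)-9-[(tert-butyldimethylsilyl)oxy]-7-iodo-2,2,6-trimethylnon-6-enenitrile
Product: 12 (6E)-7-{2-[(tert-butyldimethylsilyl)oxy]ethyl}-2,2,6,8-tetramethylnona-6,8-dienenitrile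
Conditions: Pd(OAc)2 (5 mol%), SPhos (10 mol%), K3PO4, THF/H2O (10:1), 60 °C
Reagents that add atoms: isopropenylboronic acid pinacol ester CC(=C)B1OC(C)(C)C(C)(C)O1
Why: Suzuki–Miyaura coupling with retention of olefin geometry, with a bulky biarylphosphine to carry the hindered tetrasubstituted alkenyl iodide through oxidative addition and transmetalation.

**Step 6**
Reactants: 12 (6E)-7-{2-[(tert-butyldimethylsilyl)oxy]ethyl}-2,2,6,8-tetramethylnona-6,8-dienenitrile
Product: 14 (6E)-7-{2-[(tert-butyldimethylsilyl)oxy]ethyl}-2,2,6,8-tetramethylnona-6,8-dienal, via aluminium imine 13 (not isolated)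
Conditions: i-Bu2AlH (1.3 equiv), CH2Cl2, −78 → −20 °C; aq. tartaric acid, 0 °C
Reagents that add atoms: water O
Why: Partial hydride reduction of a nitrile stops at the N-aluminoimine, which mild aqueous acid hydrolyses to the aldehyde, and the α-quaternary aldehyde cannot enolise.

**Step 7**
Reactants: 14 (6E)-7-{2-[(tert-butyldimethylsilyl)oxy]ethyl}-2,2,6,8-tetramethylnona-6,8-dienal
Product: 15 (2E,8E)-9-{2-[(tert-butyldimethylsilyl)oxy]ethyl}-N-methoxy-N,4,4,8,10-pentamethylundeca-2,8,10-trienamide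
Conditions: NaH, THF, 0 °C → rt
Reagents that add atoms: diethyl {2-[methoxy(methyl)amino]-2-oxoethyl}phosphonate CCOP(=O)(CC(=O)N(C)OC)OCC
Why: Horner–Wadsworth–Emmons olefination with a stabilised phosphonate is reliably (E)-selective with α-branched aldehydes and avoids the over-homologation seen with formyl ylides.

**Step 8**
Reactants: 15 (2E,8E)-9-{2-[(tert-butyldimethylsilyl)oxy]ethyl}-N-methoxy-N,4,4,8,10-pentamethylundeca-2,8,10-trienamide
Product: 17 (2E,8E)-9-{2-[(tert-butyldimethylsilyl)oxy]ethyl}-4,4,8,10-tetramethylundeca-2,8,10-trienal, via aluminium hemiaminal 16 (not isolated)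
Conditions: i-Bu2AlH (1.2 equiv), THF, −78 °C; aq. KNaC4H4O6 (potassium sodium tartrate)
Reagents that add atoms: none
Why: 1,2-Reduction of an N-methoxy-N-methylamide stops at the chelated tetrahedral intermediate, which releases the (E)-enal on work-up.

**Step 9**
Reactants: 17 (2E,8E)-9-{2-[(tert-butyldimethylsilyl)oxy]ethyl}-4,4,8,10-tetramethylundeca-2,8,10-trienal
Product: 20 (1S,4aS,8aS)-4-{2-[(tert-butyldimethylsilyl)oxy]ethyl}-3,4a,8,8-tetramethyl-1,2,4a,5,6,7,8,8a-octahydronaphthalene-1-carbaldehyde, via trienal iminium triflate 18 (not isolated), via cycloadduct iminium triflate 19 (not isolated)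
Conditions: (2S,5S)-5-benzyl-2-tert-butyl-3-methylimidazolidin-4-one (20 mol%), TfOH (20 mol%), MeCN/H2O (98:2), −20 → 23 °C
Reagents that add atoms: none
Why: Proposed new method: condensation of enal 17 with the second-generation imidazolidinone salt should give the (E)-iminium ion 18, whose lowered LUMO lets the C5=C6 dienophile add in normal electron demand to the electron-rich tetra-alkyl diene C7=C8–C9=C10 through a concerted, asynchronous [4+2] transition state, after which hydrolysis of 19 frees 20 and the catalyst; the closest known reaction type is the imidazolidinone-catalysed type-1 intramolecular Diels–Alder reaction of (E)-trienals to trans-fused decalins, which has not been shown for a fully substituted diene terminus that becomes a quaternary ring-fusion carbon. Ring B closes as the cyclohexene of the cycloaddition (bonds C5–C10 and C6–C7), and ring A closes in the same event as the six-membered ring of the tether (C10–C1–C2–C3–C4–C5). C5 and C10 are set relative to each other by the endo transition state of the (E)-enal with the tether on the outside position of the (8E)-diene, which places H5 and the C10 methyl trans; C6 follows from the (E)-dienophile geometry (formyl cis to H5) and is erased in step 10. The absolute sense comes from the catalyst: its benzyl group covers the Re face at the α-carbon of the iminium ion, so the diene should add to the Si face and give the (1S,4aS,8aS) adduct. The step needs endo over exo selectivity and enough reactivity at the hindered C10; the gem-dimethyl group at C4 favours the folded tether conformer, the C8 and C9 substituents destabilise the s-trans diene, and the C8=C9 olefin is formed with its methyl and side chain already in place, so no olefin isomers can arise.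

**Step 10**
Reactants: 20 (1S,4aS,8aS)-4-{2-[(tert-butyldimethylsilyl)oxy]ethyl}-3,4a,8,8-tetramethyl-1,2,4a,5,6,7,8,8a-octahydronaphthalene-1-carbaldehyde
Product: 21 tert-butyldimethyl{2-[(4aS,8aS)-2,5,5,8a-tetramethyl-3,4,4a,5,6,7,8,8a-octahydronaphthalen-1-yl]ethoxy}silane
Conditions: RhCl(PPh3)3 (1.1 equiv), toluene, 110 °C
Reagents that add atoms: none
Why: Tsuji–Wilson decarbonylation (formyl C–H oxidative addition to monovalent rhodium, CO extrusion, C–H reductive elimination) replaces the formyl group by hydrogen, and the tetrasubstituted olefin and silyl ether do not bind the metal.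

**Step 11**
Reactants: 21 tert-butyldimethyl{2-[(4aS,8aS)-2,5,5,8a-tetramethyl-3,4,4a,5,6,7,8,8a-octahydronaphthalen-1-yl]ethoxy}silane
Product: 22 2-[(4aS,8aS)-2,5,5,8a-tetramethyl-3,4,4a,5,6,7,8,8a-octahydronaphthalen-1-yl]ethan-1-ol
Conditions: Bu4NF, THF, 0 °C → rt
Reagents that add atoms: none
Why: Fluoride-driven cleavage of a primary silyl ether.

**Step 12**
Reactants: 22 2-[(4aS,8aS)-2,5,5,8a-tetramethyl-3,4,4a,5,6,7,8,8a-octahydronaphthalen-1-yl]ethan-1-ol
Product: 23 (4aS,8aS)-1-(2-iodoethyl)-2,5,5,8a-tetramethyl-3,4,4a,5,6,7,8,8a-octahydronaphthalene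
Conditions: I2, PPh3, imidazole, CH2Cl2, 0 °C → rt
Reagents that add atoms: iodine II
Why: Appel-type iodination is an SN2 displacement at a primary carbon, and imidazole buffers the acid so the tetrasubstituted olefin is not isomerised.

**Step 13**
Reactants: 24 3-methylcyclohex-2-en-1-one
Product: 26 allyl 3,3-dimethylcyclohex-1-en-1-yl carbonate, via magnesium enolate 25 (not isolated)
Conditions: MeMgBr, CuBr·SMe2 (5 mol%), THF, −30 °C; then allyl chloroformate, −78 °C → rt
Reagents that add atoms: methylmagnesium bromide C[Mg]Br; allyl chloroformate C=CCOC(=O)Cl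
Why: Copper-catalysed conjugate addition gives the enolate regiospecifically on the side of the new gem-dimethyl carbon, and the hard chloroformate acylates it on oxygen.

**Step 14**
Reactants: 26 allyl 3,3-dimethylcyclohex-1-en-1-yl carbonate
Product: 27 (2S)-3,3-dimethyl-2-(prop-2-en-1-yl)cyclohexan-1-one
Conditions: Pd2(dba)3·CHCl3 (2.5 mol%), (R,R)-ANDEN-phenyl bis(2-diphenylphosphinobenzamide) ligand (5.5 mol%), 1,4-dioxane, 23 °C
Reagents that add atoms: none
Why: Tsuji decarboxylative asymmetric allylic alkylation: zerovalent palladium ionises the allyl carbonate, CO2 is lost, and the enolate recombines with the π-allyl unit inside the chiral pocket, which sets the tertiary α-stereocentre under neutral conditions that avoid enolate equilibration and racemisation.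

**Step 15**
Reactants: 27 (2S)-3,3-dimethyl-2-(prop-2-en-1-yl)cyclohexan-1-one
Product: 28 (2S)-1,1-dimethyl-3-methylidene-2-(prop-2-en-1-yl)cyclohexane
Conditions: Zn, CH2Br2, TiCl4, THF/CH2Cl2, 0 °C → rt
Reagents that add atoms: dibromomethane BrCBr
Why: Takai–Lombardo methylenation uses a non-basic titanium methylidene equivalent, so the enolisable α-stereocentre should not epimerise.

**Step 16**
Reactants: 28 (2S)-1,1-dimethyl-3-methylidene-2-(prop-2-en-1-yl)cyclohexane
Product: 30 3-[(1S)-2,2-dimethyl-6-methylidenecyclohexyl]propan-1-ol, via alkyl(disiamyl)borane 29 (not isolated)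
Conditions: BH3·SMe2, 2-methylbut-2-ene (2 equiv), THF, 0 °C; 28, 0 °C; then NaOH, H2O2, 0 °C → rt
Reagents that add atoms: hydrogen peroxide OO
Why: Anti-Markovnikov hydroboration with bulky disiamylborane selects the monosubstituted olefin over the hindered 1,1-disubstituted exocyclic one, and oxidation gives the primary alcohol.

**Step 17**
Reactants: 30 3-[(1S)-2,2-dimethyl-6-methylidenecyclohexyl]propan-1-ol
Product: 31 3-[(1S)-2,2-dimethyl-6-methylidenecyclohexyl]propanal
Conditions: PhI(OAc)2, TEMPO (10 mol%), CH2Cl2, rt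
Reagents that add atoms: none
Why: Oxoammonium-mediated oxidation of a primary alcohol stops at the aldehyde and leaves olefins untouched.

**Step 18**
Reactants: 31 3-[(1S)-2,2-dimethyl-6-methylidenecyclohexyl]propanal
Product: 32 (2S)-2-(but-3-yn-1-yl)-1,1-dimethyl-3-methylidenecyclohexane
Conditions: dimethyl (1-diazo-2-oxopropyl)phosphonate, K2CO3, MeOH, 0 °C → rt
Reagents that add atoms: dimethyl (1-diazo-2-oxopropyl)phosphonate COP(=O)(OC)C(=[N+]=[N-])C(C)=O
Why: Seyferth–Gilbert homologation (Ohira–Bestmann variant) turns the aldehyde into the terminal alkyne with one added carbon under mild base, and the remote stereocentre is not acidic.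

**Step 19**
Reactants: 32 (2S)-2-(but-3-yn-1-yl)-1,1-dimethyl-3-methylidenecyclohexane
Product: 34 (2S)-2-[(3E)-4-iodo-3-methylbut-3-en-1-yl]-1,1-dimethyl-3-methylidenecyclohexane, via alkenyldimethylalane 33 (not isolated)
Conditions: Me3Al (2.5 equiv), Cp2ZrCl2 (25 mol%), CH2Cl2, 0 °C → rt; then I2, THF, −30 → 0 °C
Reagents that add atoms: trimethylaluminium C[Al](C)C; iodine II
Why: Zirconium-catalysed methylalumination (Negishi carboalumination) adds methyl and aluminium syn across the terminal alkyne with aluminium at the terminus, and iodinolysis with retention gives the (E)-alkenyl iodide while the 1,1-disubstituted olefin stays inert.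

**Step 20**
Reactants: 23 (4aS,8aS)-1-(2-iodoethyl)-2,5,5,8a-tetramethyl-3,4,4a,5,6,7,8,8a-octahydronaphthalene; 34 (2S)-2-[(3E)-4-iodo-3-methylbut-3-en-1-yl]-1,1-dimethyl-3-methylidenecyclohexane
Product: 36 (4aS,8aS)-1-{(3E)-6-[(1S)-2,2-dimethyl-6-methylidenecyclohexyl]-4-methylhex-3-en-1-yl}-2,5,5,8a-tetramethyl-3,4,4a,5,6,7,8,8a-octahydronaphthalene (target), via alkylzinc iodide 35 (not isolated)
Conditions: 23, Zn dust (activated with BrCH2CH2Br and Me3SiCl), LiCl, THF, 45 °C; then 34, PdCl2(dppf) (5 mol%), THF, 50 °C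
Reagents that add atoms: none
Why: Zinc insertion into the primary C–I bond followed by Negishi sp3–sp2 coupling joins the fragments with retention of the (E)-olefin geometry and touches no stereocentre.

**Compound list**

1 | but-3-yn-1-ol | C#CCCO | starting material
2 | 1-bromo-3-chloropropane | ClCCCBr | starting material
3 | lithium 4-lithiobut-3-yn-1-olate (dilithio but-3-yn-1-ol) | [Li]C#CCCO[Li] | intermediate
4 | 7-chlorohept-3-yn-1-ol | OCCC#CCCCCl | intermediate
5 | 2-methylpropanenitrile (isobutyronitrile) | CC(C)C#N | starting material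
6 | 2-lithio-2-methylpropanenitrile | [Li]C(C)(C)C#N | intermediate
7 | lithium 7-chlorohept-3-yn-1-olate | [Li]OCCC#CCCCCl | intermediate
8 | 9-hydroxy-2,2-dimethylnon-6-ynenitrile | N#CC(C)(C)CCCC#CCCO | intermediate
9 | bromomagnesium alkoxide of (6E)-7-(bromomagnesio)-9-hydroxy-2,2,6-trimethylnon-6-enenitrile | N#CC(C)(C)CCC/C(C)=C(/[Mg]Br)CCO[Mg]Br | intermediate
10 | (6E)-9-hydroxy-7-iodo-2,2,6-trimethylnon-6-enenitrile | N#CC(C)(C)CCC/C(C)=C(/I)CCO | intermediate
11 | (6E)-9-[(tert-butyldimethylsilyl)oxy]-7-iodo-2,2,6-trimethylnon-6-enenitrile | N#CC(C)(C)CCC/C(C)=C(/I)CCO[Si](C)(C)C(C)(C)C | intermediate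
12 | (6E)-7-{2-[(tert-butyldimethylsilyl)oxy]ethyl}-2,2,6,8-tetramethylnona-6,8-dienenitrile | N#CC(C)(C)CCC/C(C)=C(/C(C)=C)CCO[Si](C)(C)C(C)(C)C | intermediate
13 | N-(diisobutylalumanyl)imine of dienal 14 | CC(C)C[Al](CC(C)C)N=CC(C)(C)CCC/C(C)=C(/C(C)=C)CCO[Si](C)(C)C(C)(C)C | intermediate
14 | (6E)-7-{2-[(tert-butyldimethylsilyl)oxy]ethyl}-2,2,6,8-tetramethylnona-6,8-dienal | O=CC(C)(C)CCC/C(C)=C(/C(C)=C)CCO[Si](C)(C)C(C)(C)C | intermediate
15 | (2E,8E)-9-{2-[(tert-butyldimethylsilyl)oxy]ethyl}-N-methoxy-N,4,4,8,10-pentamethylundeca-2,8,10-trienamide | CON(C)C(=O)/C=C/C(C)(C)CCC/C(C)=C(/C(C)=C)CCO[Si](C)(C)C(C)(C)C | intermediate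
16 | O-(diisobutylalumanyl) hemiaminal from amide 15 | CON(C)C(O[Al](CC(C)C)CC(C)C)/C=C/C(C)(C)CCC/C(C)=C(/C(C)=C)CCO[Si](C)(C)C(C)(C)C | intermediate
17 | (2E,8E)-9-{2-[(tert-butyldimethylsilyl)oxy]ethyl}-4,4,8,10-tetramethylundeca-2,8,10-trienal | O=C/C=C/C(C)(C)CCC/C(C)=C(/C(C)=C)CCO[Si](C)(C)C(C)(C)C | intermediate
18 | (E)-iminium triflate of trienal 17 and (2S,5S)-5-benzyl-2-tert-butyl-3-methylimidazolidin-4-one | CC(C)(C)[C@H]1/[N+](=C/C=C/C(C)(C)CCC/C(C)=C(/C(C)=C)CCO[Si](C)(C)C(C)(C)C)[C@@H](Cc2ccccc2)C(=O)N1C.[O-]S(=O)(=O)C(F)(F)F | intermediate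
19 | iminium triflate of cycloadduct 20 and the same imidazolidinone | CC(C)(C)[Si](C)(C)OCCC1=C(C)C[C@H](C=[N+]3[C@@H](Cc4ccccc4)C(=O)N(C)[C@H]3C(C)(C)C)[C@H]2C(C)(C)CCC[C@]12C.[O-]S(=O)(=O)C(F)(F)F | intermediate
20 | (1S,4aS,8aS)-4-{2-[(tert-butyldimethylsilyl)oxy]ethyl}-3,4a,8,8-tetramethyl-1,2,4a,5,6,7,8,8a-octahydronaphthalene-1-carbaldehyde | CC(C)(C)[Si](C)(C)OCCC1=C(C)C[C@H](C=O)[C@H]2C(C)(C)CCC[C@]12C | intermediate
21 | tert-butyldimethyl{2-[(4aS,8aS)-2,5,5,8a-tetramethyl-3,4,4a,5,6,7,8,8a-octahydronaphthalen-1-yl]ethoxy}silane | CC(C)(C)[Si](C)(C)OCCC1=C(C)CC[C@H]2C(C)(C)CCC[C@]12C | intermediate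
22 | 2-[(4aS,8aS)-2,5,5,8a-tetramethyl-3,4,4a,5,6,7,8,8a-octahydronaphthalen-1-yl]ethan-1-ol | OCCC1=C(C)CC[C@H]2C(C)(C)CCC[C@]12C | intermediate
23 | (4aS,8aS)-1-(2-iodoethyl)-2,5,5,8a-tetramethyl-3,4,4a,5,6,7,8,8a-octahydronaphthalene | ICCC1=C(C)CC[C@H]2C(C)(C)CCC[C@]12C | intermediate
24 | 3-methylcyclohex-2-en-1-one | CC1=CC(=O)CCC1 | starting material
25 | bromomagnesium 3,3-dimethylcyclohex-1-en-1-olate | CC1(C)CCCC(O[Mg]Br)=C1 | intermediate
26 | allyl 3,3-dimethylcyclohex-1-en-1-yl carbonate | C=CCOC(=O)OC1=CC(C)(C)CCC1 | intermediate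
27 | (2S)-3,3-dimethyl-2-(prop-2-en-1-yl)cyclohexan-1-one | O=C1CCCC(C)(C)[C@@H]1CC=C | intermediate
28 | (2S)-1,1-dimethyl-3-methylidene-2-(prop-2-en-1-yl)cyclohexane | C=C1CCCC(C)(C)[C@@H]1CC=C | intermediate
29 | {3-[(1S)-2,2-dimethyl-6-methylidenecyclohexyl]propyl}bis(3-methylbutan-2-yl)borane | C=C1CCCC(C)(C)[C@@H]1CCCB(C(C)C(C)C)C(C)C(C)C | intermediate
30 | 3-[(1S)-2,2-dimethyl-6-methylidenecyclohexyl]propan-1-ol | C=C1CCCC(C)(C)[C@@H]1CCCO | intermediate
31 | 3-[(1S)-2,2-dimethyl-6-methylidenecyclohexyl]propanal | C=C1CCCC(C)(C)[C@@H]1CCC=O | intermediate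
32 | (2S)-2-(but-3-yn-1-yl)-1,1-dimethyl-3-methylidenecyclohexane | C=C1CCCC(C)(C)[C@@H]1CCC#C | intermediate
33 | {(1E)-4-[(1S)-2,2-dimethyl-6-methylidenecyclohexyl]-2-methylbut-1-en-1-yl}dimethylalumane | C=C1CCCC(C)(C)[C@@H]1CC/C(C)=C/[Al](C)C | intermediate
34 | (2S)-2-[(3E)-4-iodo-3-methylbut-3-en-1-yl]-1,1-dimethyl-3-methylidenecyclohexane | C=C1CCCC(C)(C)[C@@H]1CC/C(C)=C/I | intermediate
35 | {2-[(4aS,8aS)-2,5,5,8a-tetramethyl-3,4,4a,5,6,7,8,8a-octahydronaphthalen-1-yl]ethyl}zinc iodide | I[Zn]CCC1=C(C)CC[C@H]2C(C)(C)CCC[C@]12C | intermediate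
36 | (4aS,8aS)-1-{(3E)-6-[(1S)-2,2-dimethyl-6-methylidenecyclohexyl]-4-methylhex-3-en-1-yl}-2,5,5,8a-tetramethyl-3,4,4a,5,6,7,8,8a-octahydronaphthalene (CNP0271776.1) | C=C1CCCC(C)(C)[C@@H]1CC/C(C)=C/CCC1=C(C)CC[C@H]2C(C)(C)CCC[C@]12C | target

**Totals**

Total step count: 20. Longest linear sequence: 13 steps (steps 1–12, then step 20). The ring C branch (steps 13–19) is 7 steps and joins in step 20.

**The three steps most likely to fail**

1. Step 9 (bears the label). Bond formation at the fully substituted C10 next to the neopentyl C5 may be too slow under iminium catalysis. The acid co-catalyst may then isomerise the electron-rich diene or cleave the silyl ether before cycloaddition, and endo or facial control may erode at the higher temperature needed. Fallback (known auxiliary-controlled, Lewis acid-promoted intramolecular Diels–Alder chemistry), setting out from dienal 14 and returning at aldehyde 20: Horner–Wadsworth–Emmons reaction of 14 with diethyl {2-[(4S)-4-benzyl-2-oxo-1,3-oxazolidin-3-yl]-2-oxoethyl}phosphonate (LiCl, i-Pr2NEt, MeCN) should give (4S)-4-benzyl-3-[(2E,8E)-9-{2-[(tert-butyldimethylsilyl)oxy]ethyl}-4,4,8,10-tetramethylundeca-2,8,10-trienoyl]-1,3-oxazolidin-2-one F1. Me2AlCl (1.4 equiv, CH2Cl2, −30 → 0 °C) should chelate both imide carbonyls, hold the enoyl unit s-cis and let the benzyl group cover the Re face at the α-carbon, so that the endo cycloaddition on the Si face gives the imide cycloadduct (4S)-4-benzyl-3-{[(1S,4aS,8aS)-4-{2-[(tert-butyldimethylsilyl)oxy]ethyl}-3,4a,8,8-tetramethyl-1,2,4a,5,6,7,8,8a-octahydronaphthalen-1-yl]carbonyl}-1,3-oxazolidin-2-one F2. LiBH4 (THF, MeOH, 0 °C) should cleave the auxiliary to the primary alcohol [(1S,4aS,8aS)-4-{2-[(tert-butyldimethylsilyl)oxy]ethyl}-3,4a,8,8-tetramethyl-1,2,4a,5,6,7,8,8a-octahydronaphthalen-1-yl]methanol F3, and PhI(OAc)2/TEMPO oxidation returns to 20.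

2. Step 3. Methyl addition to the nitrile, incomplete carbometalation, or leakage of regio- and stereocontrol in the iron-catalysed step would spoil the (E) geometry on which the key step depends. Fallback (enol triflate cross-coupling instead of alkyne carbometalation), setting out from 2, with methyl isobutyrate and 3-acetyloxolan-2-one as further commercial materials, and returning at dienal 14:
   - Alkylation of the lithium enolate of methyl isobutyrate with 2 should give methyl 5-chloro-2,2-dimethylpentanoate F4.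
   - LiAlH4 gives 5-chloro-2,2-dimethylpentan-1-ol F5; Swern oxidation gives 5-chloro-2,2-dimethylpentanal F6; HC(OMe)3, MeOH and TsOH (cat.) give 5-chloro-1,1-dimethoxy-2,2-dimethylpentane F7.
   - Finkelstein exchange (NaI, acetone) gives 5-iodo-1,1-dimethoxy-2,2-dimethylpentane F8, and zinc insertion (Zn, LiCl, THF) gives (5,5-dimethoxy-4,4-dimethylpentyl)zinc iodide F9.
   - 3-Acetyloxolan-2-one with Tf2O and DBU (CH2Cl2, −78 °C, non-chelating conditions) should give (1E)-1-(2-oxooxolan-3-ylidene)ethyl trifluoromethanesulfonate F10.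
   - Negishi coupling of F9 with F10 (Pd(PPh3)4, THF, 50 °C, retention) gives (3E)-3-(7,7-dimethoxy-6,6-dimethylheptan-2-ylidene)oxolan-2-one F11.
   - MeLi (2.5 equiv, THF, −78 → 0 °C) opens the lactone to (3E)-3-(2-hydroxyethyl)-9,9-dimethoxy-2,4,8,8-tetramethylnon-3-en-2-ol F12, and TBSCl/imidazole silylates the primary hydroxyl to the mono-silyl ether (3E)-3-{2-[(tert-butyldimethylsilyl)oxy]ethyl}-9,9-dimethoxy-2,4,8,8-tetramethylnon-3-en-2-ol F13.
   - Syn-dehydration with methyl N-(triethylammoniosulfonyl)carbamate (Burgess dehydration), which can only eliminate toward a methyl group, gives the diene acetal tert-butyl{[(3E)-9,9-dimethoxy-4,8,8-trimethyl-3-(prop-1-en-2-yl)non-3-en-1-yl]oxy}dimethylsilane F14.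
   - Pyridinium tosylate in wet acetone hydrolyses the dimethyl acetal and returns to 14.

3. Step 14. Ionisation and C–C bond formation at the enolate carbon next to the gem-dimethyl group may be slow, the enantioselectivity for this tertiary centre may be low, and the product may racemise by enolisation. Fallback (resolution instead of asymmetric catalysis), setting out from 26 and returning at 27: allylation of 26 with achiral Pd(PPh3)4 (THF, rt) should give racemic 3,3-dimethyl-2-(prop-2-en-1-yl)cyclohexan-1-one F15. Thermodynamic reduction (Na, i-PrOH, toluene, reflux) gives the diequatorial racemic trans-3,3-dimethyl-2-(prop-2-en-1-yl)cyclohexan-1-ol F16. Kinetic resolution with immobilised Candida antarctica lipase B and vinyl acetate (t-BuOMe, 30 °C, to about half conversion) is expected, by the usual preference of lipases for the (1R) secondary alcohol, to leave (1S,2S)-3,3-dimethyl-2-(prop-2-en-1-yl)cyclohexan-1-ol F17 and to acetylate its antipode to (1R,2R)-3,3-dimethyl-2-(prop-2-en-1-yl)cyclohexyl acetate F18, which is separated. Buffered oxidation of F17 (PhI(OAc)2, TEMPO, CH2Cl2) returns to 27 without touching the α-stereocentre.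

**Further compounds**

F1 | step 9 | (4S)-4-benzyl-3-[(2E,8E)-9-{2-[(tert-butyldimethylsilyl)oxy]ethyl}-4,4,8,10-tetramethylundeca-2,8,10-trienoyl]-1,3-oxazolidin-2-one | O=C(/C=C/C(C)(C)CCC/C(C)=C(/C(C)=C)CCO[Si](C)(C)C(C)(C)C)N1[C@@H](Cc2ccccc2)COC1=O
F2 | step 9 | (4S)-4-benzyl-3-{[(1S,4aS,8aS)-4-{2-[(tert-butyldimethylsilyl)oxy]ethyl}-3,4a,8,8-tetramethyl-1,2,4a,5,6,7,8,8a-octahydronaphthalen-1-yl]carbonyl}-1,3-oxazolidin-2-one | CC(C)(C)[Si](C)(C)OCCC1=C(C)C[C@H](C(=O)N3[C@@H](Cc4ccccc4)COC3=O)[C@H]2C(C)(C)CCC[C@]12C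
F3 | step 9 | [(1S,4aS,8aS)-4-{2-[(tert-butyldimethylsilyl)oxy]ethyl}-3,4a,8,8-tetramethyl-1,2,4a,5,6,7,8,8a-octahydronaphthalen-1-yl]methanol | CC(C)(C)[Si](C)(C)OCCC1=C(C)C[C@H](CO)[C@H]2C(C)(C)CCC[C@]12C
F4 | step 3 | methyl 5-chloro-2,2-dimethylpentanoate | COC(=O)C(C)(C)CCCCl
F5 | step 3 | 5-chloro-2,2-dimethylpentan-1-ol | OCC(C)(C)CCCCl
F6 | step 3 | 5-chloro-2,2-dimethylpentanal | O=CC(C)(C)CCCCl
F7 | step 3 | 5-chloro-1,1-dimethoxy-2,2-dimethylpentane | COC(OC)C(C)(C)CCCCl
F8 | step 3 | 5-iodo-1,1-dimethoxy-2,2-dimethylpentane | COC(OC)C(C)(C)CCCI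
F9 | step 3 | (5,5-dimethoxy-4,4-dimethylpentyl)zinc iodide | COC(OC)C(C)(C)CCC[Zn]I
F10 | step 3 | (1E)-1-(2-oxooxolan-3-ylidene)ethyl trifluoromethanesulfonate | FC(F)(F)S(=O)(=O)O/C(C)=C1/C(=O)OCC1
F11 | step 3 | (3E)-3-(7,7-dimethoxy-6,6-dimethylheptan-2-ylidene)oxolan-2-one | COC(OC)C(C)(C)CCC/C(C)=C1/C(=O)OCC1
F12 | step 3 | (3E)-3-(2-hydroxyethyl)-9,9-dimethoxy-2,4,8,8-tetramethylnon-3-en-2-ol | COC(OC)C(C)(C)CCC/C(C)=C(/C(C)(C)O)CCO
F13 | step 3 | (3E)-3-{2-[(tert-butyldimethylsilyl)oxy]ethyl}-9,9-dimethoxy-2,4,8,8-tetramethylnon-3-en-2-ol | COC(OC)C(C)(C)CCC/C(C)=C(/C(C)(C)O)CCO[Si](C)(C)C(C)(C)C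
F14 | step 3 | tert-butyl{[(3E)-9,9-dimethoxy-4,8,8-trimethyl-3-(prop-1-en-2-yl)non-3-en-1-yl]oxy}dimethylsilane | COC(OC)C(C)(C)CCC/C(C)=C(/C(C)=C)CCO[Si](C)(C)C(C)(C)C
F15 | step 14 | racemic 3,3-dimethyl-2-(prop-2-en-1-yl)cyclohexan-1-one (both enantiomers written) | O=C1CCCC(C)(C)[C@@H]1CC=C.O=C1CCCC(C)(C)[C@H]1CC=C
F16 | step 14 | racemic trans-3,3-dimethyl-2-(prop-2-en-1-yl)cyclohexan-1-ol (both enantiomers written) | O[C@H]1CCCC(C)(C)[C@@H]1CC=C.O[C@@H]1CCCC(C)(C)[C@H]1CC=C
F17 | step 14 | (1S,2S)-3,3-dimethyl-2-(prop-2-en-1-yl)cyclohexan-1-ol | O[C@H]1CCCC(C)(C)[C@@H]1CC=C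
F18 | step 14 | (1R,2R)-3,3-dimethyl-2-(prop-2-en-1-yl)cyclohexyl acetate | CC(=O)O[C@@H]1CCCC(C)(C)[C@H]1CC=C
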